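A direct plan would grow the whole C20 chain linearly, setting C12′ and C5′ by allyl- and propargylboration of enals, as far as the bis-silylated allylic alcohol A1.
A1 would then be taken in four operations (halogenation, copper-catalysed alkynylation, C-desilylation, borylation) to alkynyl boronate A2.
The arene would be made last, by heating A2 with pyranone A3 (cycloaddition, then decarboxylation) to aryl boronate A4, followed by C–B oxidation and desilylation.
Its weakest steps would be: the thermal benzannulation, which would need about 150 °C beside two 3-siloxy-1,5-diene units and a labile skipped enyne, with unproven regiochemistry of the pyranone/alkyne pairing;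
the alkynylation of the allylic halide, where SN2′ attack, erosion of the 2′E geometry and base-induced isomerisation of the 1,4-enyne would compete;
and the six operations from A1 to the phenol, which would add length but no complexity, since they only build a benzene ring that can be bought.

The arene is bought and the chain is completed through isoprene. The feature exploited is the 2-methylbut-2-ene-1,4-diyl unit C1′–C4′ (side chain numbered from the benzylic carbon) that links ring carbon C2 of the phenol to the carbinol C5′: it is one molecule of isoprene, which a nickel-catalysed three-component coupling inserts between an aryl boronic acid and a C15 enal. In one operation this forms the aryl–C1′ and C4′–C5′ bonds, fixes the 2′E alkene and sets C5′ under ligand control; C12′ is set earlier by catalytic allylboration. No ring synthesis, allylic halide, alkyne homologation or C–B oxidation remains.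

Key step: step 11

Remark: L* is the monodentate phosphoramidite O,O′-(1,1′-binaphthyl-2,2′-diyl) N,N-bis(1-phenylethyl)phosphoramidite, (S,R,R) or (R,S,S); its sense of induction in step 11 cannot be predicted, so the enantiomer giving 5′R would be fixed by a calibration run on a model enal (Mosher ester analysis).

Step 1
Reactants: 1 geranyl acetate
Product: 2 (2E,6E)-8-hydroxy-3,7-dimethylocta-2,6-dien-1-yl acetate
Conditions: SeO2 (10 mol %), t-BuOOH (70% aq.), salicylic acid (10 mol %), CH2Cl2, rt
Reagents that add atoms: selenium dioxide, O=[Se]=O (catalytic oxygen carrier); tert-butyl hydroperoxide, CC(C)(C)OO (stoichiometric oxygen source)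
Why: Riley allylic oxidation (ene reaction of SeO2, then [2,3]-sigmatropic shift) should hydroxylate the E-methyl group of the terminal, most electron-rich alkene, the 2,3-alkene being deactivated by the allylic acetate.

Step 2
Reactants: 2 (2E,6E)-8-hydroxy-3,7-dimethylocta-2,6-dien-1-yl acetate
Product: 3 (2E,6E)-3,7-dimethyl-8-oxoocta-2,6-dien-1-yl acetate
Conditions: MnO2, CH2Cl2, rt
Reagents that add atoms: none
Why: MnO2 oxidation is specific for allylic alcohols under neutral conditions, so the E-enal should form without alkene isomerisation or loss of the acetate.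

Step 3
Reactants: 3 (2E,6E)-3,7-dimethyl-8-oxoocta-2,6-dien-1-yl acetate; 4 allylboronic acid pinacol ester
Product: 6 (2E,6E,8R)-8-hydroxy-3,7-dimethylundeca-2,6,10-trien-1-yl acetate, via pinacol borate ester 5 (not isolated)
Conditions: 4 (1.2 equiv), (R)-TRIP [(R)-3,3′-bis(2,4,6-triisopropylphenyl)-1,1′-binaphthyl-2,2′-diyl hydrogen phosphate, 5 mol %], 4 Å MS, toluene, −30 °C; aq. NaHCO3
Reagents that add atoms: none
Why: Chiral phosphoric acid-catalysed allylboration runs through a closed chair transition state in which the acid hydrogen-bonds to a boronate oxygen and the formyl hydrogen; the (R)-catalyst is expected to deliver allyl to the Re face (as for (R)-1-phenylbut-3-en-1-ol from benzaldehyde), which sets C12′ (C8 of 6) as R.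

Step 4
Reactants: 6 (2E,6E,8R)-8-hydroxy-3,7-dimethylundeca-2,6,10-trien-1-yl acetate
Product: 7 (2E,6E,8R)-8-(tert-butyldimethylsilyloxy)-3,7-dimethylundeca-2,6,10-trien-1-yl acetate
Conditions: TBSCl, imidazole, DMF, rt
Reagents that add atoms: tert-butyldimethylsilyl chloride, CC(C)(C)[Si](C)(C)Cl
Why: Imidazole-promoted silylation masks the C12′ hydroxyl, which would otherwise be oxidised by MnO2 in step 7 and could be ionised by nickel and boron in step 11.

Step 5
Reactants: 7 (2E,6E,8R)-8-(tert-butyldimethylsilyloxy)-3,7-dimethylundeca-2,6,10-trien-1-yl acetate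
Product: 8 (2E,6E,8R)-8-(tert-butyldimethylsilyloxy)-3,7,11-trimethyldodeca-2,6,10-trien-1-yl acetate
Conditions: 2-methyl-2-butene (large excess), (H2IMes)(PCy3)Cl2Ru=CHPh (second-generation Grubbs catalyst, 5 mol %), CH2Cl2, 35 °C, closed vessel
Reagents that add atoms: 2-methyl-2-butene, CC=C(C)C
Why: Olefin cross-metathesis with excess 2-methyl-2-butene turns the monosubstituted vinyl group into the prenyl terminus, the trisubstituted alkenes of the chain being too hindered to enter the catalytic cycle at a comparable rate.

Step 6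
Reactants: 8 (2E,6E,8R)-8-(tert-butyldimethylsilyloxy)-3,7,11-trimethyldodeca-2,6,10-trien-1-yl acetate
Product: 9 (2E,6E,8R)-8-(tert-butyldimethylsilyloxy)-3,7,11-trimethyldodeca-2,6,10-trien-1-ol
Conditions: K2CO3 (cat.), MeOH, 0 °C → rt
Reagents that add atoms: none
Why: Base-catalysed transesterification with methanol removes the primary acetate and leaves the secondary silyl ether untouched.

Step 7
Reactants: 9 (2E,6E,8R)-8-(tert-butyldimethylsilyloxy)-3,7,11-trimethyldodeca-2,6,10-trien-1-ol
Product: 10 (2E,6E,8R)-8-(tert-butyldimethylsilyloxy)-3,7,11-trimethyldodeca-2,6,10-trienal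
Conditions: MnO2, CH2Cl2, rt
Reagents that add atoms: none
Why: MnO2 oxidation of the primary allylic alcohol should give the E-enal, the only other allylic oxygen being silylated.

Step 8
Reactants: 11 4-methoxy-2-methylphenol
Product: 12 2-bromo-4-methoxy-6-methylphenol
Conditions: NBS (1.0 equiv), i-Pr2NH (10 mol %), CH2Cl2, 0 °C, dark
Reagents that add atoms: N-bromosuccinimide, O=C1CCC(=O)N1Br
Why: Electrophilic aromatic bromination, amine-catalysed for ortho delivery, should occur at C6, the only free position ortho to the hydroxyl group (para is blocked by OCH3, the other ortho position by CH3).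

Step 9
Reactants: 12 2-bromo-4-methoxy-6-methylphenol
Product: 13 tert-butyl(2-bromo-4-methoxy-6-methylphenoxy)dimethylsilane
Conditions: TBSCl, imidazole, DMAP (cat.), DMF, 40 °C
Reagents that add atoms: tert-butyldimethylsilyl chloride, CC(C)(C)[Si](C)(C)Cl
Why: Silyl ether formation protects the phenol against the organolithium of step 10 and keeps the aryl partner of step 11 free of an acidic OH; fluoride removes it later together with the C12′ silyl group.

Step 10
Reactants: 13 tert-butyl(2-bromo-4-methoxy-6-methylphenoxy)dimethylsilane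
Product: 16 [2-(tert-butyldimethylsilyloxy)-5-methoxy-3-methylphenyl]boronic acid, via aryllithium 14 (not isolated), via lithium triisopropoxyborate 15 (not isolated)
Conditions: B(Oi-Pr)3 (1.5 equiv), THF/toluene, −78 °C; n-BuLi (1.1 equiv, slow addition); → −20 °C; 1 M HCl, 0 °C, brief
Reagents that add atoms: triisopropyl borate, CC(C)OB(OC(C)C)OC(C)C; water, O
Why: Bromine–lithium exchange with the borate already present (in situ trapping) should intercept the ortho-silyloxy aryllithium before silicon can migrate from oxygen to carbon, and hydrolysis of the ate complex gives the boronic acid.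

Step 11
Reactants: 10 (2E,6E,8R)-8-(tert-butyldimethylsilyloxy)-3,7,11-trimethyldodeca-2,6,10-trienal; 16 [2-(tert-butyldimethylsilyloxy)-5-methoxy-3-methylphenyl]boronic acid; 17 isoprene
Product: 19 (2E,5R,6E,10E,12R)-12-(tert-butyldimethylsilyloxy)-1-[2-(tert-butyldimethylsilyloxy)-5-methoxy-3-methylphenyl]-3,7,11,15-tetramethylhexadeca-2,6,10,14-tetraen-5-ol, via boric acid monoester 18 (not isolated)
Conditions: Ni(cod)2 (10 mol %), L* (12 mol %), 16 (1.5 equiv), 17 (5 equiv), 4 Å MS, THF, 0 °C → rt, argon; pH 7 buffer
Reagents that add atoms: none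
Why: Proposed new method: zerovalent nickel bound to isoprene and the boron-activated aldehyde should undergo oxidative cyclisation at the diene terminus next to the methyl-bearing carbon to an η3-allyl oxanickelacycle (C4′–C5′ bond), boron then takes over the alkoxide as the aryl group passes to nickel, and aryl–allyl reductive elimination at the unsubstituted allyl terminus forms the aryl–C1′ bond and returns the catalyst. The closest known reaction type is the nickel-catalysed three-component connection of phenylmetal reagents, isoprene and aldehydes to (E)-3-methyl-5-phenylpent-3-en-1-ols, taken together with phosphoramidite–nickel-catalysed enantioselective couplings of 1,3-dienes with aldehydes; enantiocontrol in the arylative 1,4-connection of isoprene with an enal is not established. No ring is closed, the nickelacycle being transient. The new stereocentre C5′ is set in the oxidative cyclisation by the chiral ligand, which selects the aldehyde face (catalyst control; the remote C12′ centre cannot interfere). The step needs regiocontrol, 2′E geometry and 1,2-selectivity: the methyl group of isoprene makes C3′ a quaternary allyl terminus at which aryl transfer is disfavoured, so the aryl goes to C1′; the C4′ tether can reach the nickel-bound oxygen only from the syn position of the allyl unit, which on elimination gives the E alkene; and the β,β-disubstituted C6′=C7′ bond of the enal is too hindered for conjugate pathways, while the isolated trisubstituted alkenes do not compete with the diene for nickel. Molecular sieves keep the medium aprotic, so that protonation of the nickel–diene complex (hydroarylation of isoprene) should not compete with capture by the aldehyde.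

Step 12
Reactants: 19 (2E,5R,6E,10E,12R)-12-(tert-butyldimethylsilyloxy)-1-[2-(tert-butyldimethylsilyloxy)-5-methoxy-3-methylphenyl]-3,7,11,15-tetramethylhexadeca-2,6,10,14-tetraen-5-ol
Product: 20 2-[(2E,5R,6E,10E,12R)-5,12-dihydroxy-3,7,11,15-tetramethylhexadeca-2,6,10,14-tetraen-1-yl]-4-methoxy-6-methylphenol (CNP0269739.1)
Conditions: TBAF/AcOH (1:1, 6 equiv), THF, rt → 40 °C, argon
Reagents that add atoms: none
Why: Fluoride-induced desilylation (driven by Si–F bond formation), buffered with acetic acid, should cleave the aryl and the secondary silyl ether without ionising the allylic alcohols or oxidising the phenoxide.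

Compound list
1 | geranyl acetate, (2E)-3,7-dimethylocta-2,6-dien-1-yl acetate | CC(C)=CCC/C(C)=C/COC(C)=O | starting material
2 | (2E,6E)-8-hydroxy-3,7-dimethylocta-2,6-dien-1-yl acetate | CC(=O)OC/C=C(\C)CC/C=C(\C)CO | intermediate
3 | (2E,6E)-3,7-dimethyl-8-oxoocta-2,6-dien-1-yl acetate | CC(=O)OC/C=C(\C)CC/C=C(\C)C=O | intermediate
4 | allylboronic acid pinacol ester, 4,4,5,5-tetramethyl-2-(prop-2-en-1-yl)-1,3,2-dioxaborolane | C=CCB1OC(C)(C)C(C)(C)O1 | starting material
5 | pinacol borate ester of 6 (O–Bpin at C8) | CC(=O)OC/C=C(\C)CC/C=C(\C)[C@H](OB1OC(C)(C)C(C)(C)O1)CC=C | intermediate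
6 | (2E,6E,8R)-8-hydroxy-3,7-dimethylundeca-2,6,10-trien-1-yl acetate | CC(=O)OC/C=C(\C)CC/C=C(\C)[C@H](O)CC=C | intermediate
7 | (2E,6E,8R)-8-(tert-butyldimethylsilyloxy)-3,7-dimethylundeca-2,6,10-trien-1-yl acetate | CC(=O)OC/C=C(\C)CC/C=C(\C)[C@H](O[Si](C)(C)C(C)(C)C)CC=C | intermediate
8 | (2E,6E,8R)-8-(tert-butyldimethylsilyloxy)-3,7,11-trimethyldodeca-2,6,10-trien-1-yl acetate | CC(=O)OC/C=C(\C)CC/C=C(\C)[C@H](O[Si](C)(C)C(C)(C)C)CC=C(C)C | intermediate
9 | (2E,6E,8R)-8-(tert-butyldimethylsilyloxy)-3,7,11-trimethyldodeca-2,6,10-trien-1-ol | OC/C=C(\C)CC/C=C(\C)[C@H](O[Si](C)(C)C(C)(C)C)CC=C(C)C | intermediate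
10 | (2E,6E,8R)-8-(tert-butyldimethylsilyloxy)-3,7,11-trimethyldodeca-2,6,10-trienal | O=C/C=C(\C)CC/C=C(\C)[C@H](O[Si](C)(C)C(C)(C)C)CC=C(C)C | intermediate
11 | 4-methoxy-2-methylphenol | COc1ccc(O)c(C)c1 | starting material
12 | 2-bromo-4-methoxy-6-methylphenol | COc1cc(C)c(O)c(Br)c1 | intermediate
13 | tert-butyl(2-bromo-4-methoxy-6-methylphenoxy)dimethylsilane | COc1cc(C)c(O[Si](C)(C)C(C)(C)C)c(Br)c1 | intermediate
14 | [2-(tert-butyldimethylsilyloxy)-5-methoxy-3-methylphenyl]lithium | COc1cc(C)c(O[Si](C)(C)C(C)(C)C)c([Li])c1 | intermediate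
15 | lithium [2-(tert-butyldimethylsilyloxy)-5-methoxy-3-methylphenyl]tri(propan-2-yloxy)borate | [Li+].COc1cc(C)c(O[Si](C)(C)C(C)(C)C)c([B-](OC(C)C)(OC(C)C)OC(C)C)c1 | intermediate
16 | [2-(tert-butyldimethylsilyloxy)-5-methoxy-3-methylphenyl]boronic acid | COc1cc(C)c(O[Si](C)(C)C(C)(C)C)c(B(O)O)c1 | intermediate
17 | isoprene, 2-methylbuta-1,3-diene | C=CC(C)=C | starting material
18 | boric acid monoester of 19 (O–B(OH)2 at C5) | COc1cc(C)c(O[Si](C)(C)C(C)(C)C)c(C/C=C(\C)C[C@@H](OB(O)O)/C=C(\C)CC/C=C(\C)[C@H](O[Si](C)(C)C(C)(C)C)CC=C(C)C)c1 | intermediate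
19 | (2E,5R,6E,10E,12R)-12-(tert-butyldimethylsilyloxy)-1-[2-(tert-butyldimethylsilyloxy)-5-methoxy-3-methylphenyl]-3,7,11,15-tetramethylhexadeca-2,6,10,14-tetraen-5-ol | COc1cc(C)c(O[Si](C)(C)C(C)(C)C)c(C/C=C(\C)C[C@@H](O)/C=C(\C)CC/C=C(\C)[C@H](O[Si](C)(C)C(C)(C)C)CC=C(C)C)c1 | intermediate
20 | 2-[(2E,5R,6E,10E,12R)-5,12-dihydroxy-3,7,11,15-tetramethylhexadeca-2,6,10,14-tetraen-1-yl]-4-methoxy-6-methylphenol (CNP0269739.1) | COc1cc(C)c(O)c(C/C=C(\C)C[C@@H](O)/C=C(\C)CC/C=C(\C)[C@H](O)CC=C(C)C)c1 | target

Total step count: 12. Longest linear sequence: 9 steps (steps 1–7, 11, 12); the arene branch (steps 8–10) joins at step 11.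

Steps most likely to fail

Step 11 (proposed new method). The chiral nickel catalyst may fail to distinguish the two faces of the aldehyde during oxidative cyclisation, so that C5′ would form without control. The fallback uses known chemistry, sets out from 10, 13 and 17 and comes back at 19. Bromide 13 would be converted through aryllithium 14 and ZnCl2 (0.5 equiv) into bis[2-(tert-butyldimethylsilyloxy)-5-methoxy-3-methylphenyl]zinc F1. The coupling would then be run in its established achiral form [Ni(acac)2 (cat.), F1, isoprene 17, THF, rt] from 10 to the C5′-epimeric alcohols F2. MnO2 would oxidise the allylic C5′ hydroxyl of F2 under neutral conditions to dienone F3. Reduction of F3 with catecholborane and (S)-2-methyl-CBS-oxazaborolidine would funnel both epimers into 19; 5′R is expected if the alkenyl group acts as the large substituent, as in the reduction of acetophenone to (R)-1-phenylethanol.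

Step 10. The ortho-lithiated aryl silyl ether 14 may rearrange by 1,3-migration of silicon from oxygen to carbon before it is trapped, and the electron-rich boronic acid may lose boron during the acidic work-up. The fallback sets out from 13 and comes back at 16 without an aryllithium. Palladium-catalysed Miyaura borylation [Pd(dppf)Cl2, B2pin2, KOAc, dioxane, 80 °C] would give pinacol boronate F4, and the pinacol ester would be cleaved with NaIO4/NH4OAc in aqueous acetone.

Step 3. Background addition of 4 and loose binding of the α-branched enal 3 to the phosphoric acid may erode facial selectivity at C12′. The fallback sets out from 3 and comes back at 6, moving stereocontrol from the catalyst to a stoichiometric chiral borane. Brown allylboration with B-allylbis(isopinocampheyl)borane of the (−)-α-pinene series [(+)-Ipc2BOMe, allylmagnesium bromide, Et2O, −78 °C] would give the bis(isopinocampheyl)borinate of 6 F5, which a buffered H2O2 work-up (pH 7) would cleave without loss of the acetate.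

Further compounds
F1 | step 11 | bis[2-(tert-butyldimethylsilyloxy)-5-methoxy-3-methylphenyl]zinc | COc1cc(C)c(O[Si](C)(C)C(C)(C)C)c([Zn]c2cc(OC)cc(C)c2O[Si](C)(C)C(C)(C)C)c1
F2 | step 11 | (2E,5RS,6E,10E,12R)-12-(tert-butyldimethylsilyloxy)-1-[2-(tert-butyldimethylsilyloxy)-5-methoxy-3-methylphenyl]-3,7,11,15-tetramethylhexadeca-2,6,10,14-tetraen-5-ol (both C5 epimers) | COc1cc(C)c(O[Si](C)(C)C(C)(C)C)c(C/C=C(\C)CC(O)/C=C(\C)CC/C=C(\C)[C@H](O[Si](C)(C)C(C)(C)C)CC=C(C)C)c1
F3 | step 11 | (2E,6E,10E,12R)-12-(tert-butyldimethylsilyloxy)-1-[2-(tert-butyldimethylsilyloxy)-5-methoxy-3-methylphenyl]-3,7,11,15-tetramethylhexadeca-2,6,10,14-tetraen-5-one | COc1cc(C)c(O[Si](C)(C)C(C)(C)C)c(C/C=C(\C)CC(=O)/C=C(\C)CC/C=C(\C)[C@H](O[Si](C)(C)C(C)(C)C)CC=C(C)C)c1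
F4 | step 10 | tert-butyl[4-methoxy-2-methyl-6-(4,4,5,5-tetramethyl-1,3,2-dioxaborolan-2-yl)phenoxy]dimethylsilane | COc1cc(C)c(O[Si](C)(C)C(C)(C)C)c(B2OC(C)(C)C(C)(C)O2)c1
F5 | step 3 | bis(isopinocampheyl)borinate of 6 (O–B(Ipc)2 at C8, Ipc from (−)-α-pinene) | CC(=O)OC/C=C(\C)CC/C=C(\C)[C@H](OB([C@H]1C[C@H]2C[C@@H]([C@@H]1C)C2(C)C)[C@H]1C[C@H]2C[C@@H]([C@@H]1C)C2(C)C)CC=C
A1 | direct plan | (2E,5R,6E,10E,12R)-5,12-bis(tert-butyldimethylsilyloxy)-3,7,11,15-tetramethylhexadeca-2,6,10,14-tetraen-1-ol | OC/C=C(\C)C[C@@H](O[Si](C)(C)C(C)(C)C)/C=C(\C)CC/C=C(\C)[C@H](O[Si](C)(C)C(C)(C)C)CC=C(C)C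
A2 | direct plan | 2-[(4E,7R,8E,12E,14R)-7,14-bis(tert-butyldimethylsilyloxy)-5,9,13,17-tetramethyloctadeca-4,8,12,16-tetraen-1-yn-1-yl]-4,4,5,5-tetramethyl-1,3,2-dioxaborolane | CC1(C)OB(OC1(C)C)C#CC/C=C(\C)C[C@@H](O[Si](C)(C)C(C)(C)C)/C=C(\C)CC/C=C(\C)[C@H](O[Si](C)(C)C(C)(C)C)CC=C(C)C
A3 | direct plan | 4-methoxy-6-methyl-2H-pyran-2-one | COC1=CC(=O)OC(C)=C1
A4 | direct plan | 2-{2-[(2E,5R,6E,10E,12R)-5,12-bis(tert-butyldimethylsilyloxy)-3,7,11,15-tetramethylhexadeca-2,6,10,14-tetraen-1-yl]-4-methoxy-6-methylphenyl}-4,4,5,5-tetramethyl-1,3,2-dioxaborolane | COc1cc(C)c(B2OC(C)(C)C(C)(C)O2)c(C/C=C(\C)C[C@@H](O[Si](C)(C)C(C)(C)C)/C=C(\C)CC/C=C(\C)[C@H](O[Si](C)(C)C(C)(C)C)CC=C(C)C)c1
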